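**Retrosynthetic overview**
- Last step is a global hydrogenolysis; before it the depside C–O ester bond is made from 4‑O‑benzyl‑2‑O‑methyl‑divaric acid and benzyl divarate.
- Both halves come from one intermediate, 7‑(benzyloxy)‑2,2‑dimethyl‑5‑propyl‑1,3‑benzodioxin‑4‑one (ring‑opening/methylation for one half, debenzylation/benzyl‑oxide opening for the other).
- Key C–C disconnection: aryl–propyl bond → aryl triflate + propanal. The aldehyde carbon is used as a nucleophile (N–H hydrazone, Ni catalysis, loss of N2), so two natively electrophilic carbons are joined.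
- The triflate comes from the acetonide of 2,4,6‑trihydroxybenzoic acid (7‑O‑benzylation, triflation): one phenolic oxygen is traded for the propyl chain.
- Ring order: no ring is built. Both benzene rings are bought, and the dioxinone ring is only a protecting group, opened in steps 4 and 6.

Assumptions: the target has no stereocentre, so no stereocontrol is needed; compound 1 is taken as a catalogue compound.

**Step 1**
Reactants: 1 5,7‑dihydroxy‑2,2‑dimethyl‑4H‑benzo[d][1,3]dioxin‑4‑one; 2 benzyl bromide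
Product: 3 7‑(benzyloxy)‑5‑hydroxy‑2,2‑dimethyl‑4H‑benzo[d][1,3]dioxin‑4‑one
Conditions: BnBr (1.05 eq), K2CO3 (1.1 eq), acetone, rt
Reagents that add atoms: benzyl bromide BrCc1ccccc1
Why: Williamson etherification; the 7‑OH is the more acidic, non‑chelated phenol (the 5‑OH is hydrogen‑bonded to C4=O), so mono‑benzylation is regioselective.

**Step 2**
Reactants: 3 7‑(benzyloxy)‑5‑hydroxy‑2,2‑dimethyl‑4H‑benzo[d][1,3]dioxin‑4‑one; 4 trifluoromethanesulfonic anhydride
Product: 5 7‑(benzyloxy)‑2,2‑dimethyl‑4‑oxo‑4H‑benzo[d][1,3]dioxin‑5‑yl trifluoromethanesulfonate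
Conditions: Tf2O (1.2 eq), pyridine, CH2Cl2, 0 °C
Reagents that add atoms: trifluoromethanesulfonic anhydride O=S(=O)(OS(=O)(=O)C(F)(F)F)C(F)(F)F
Why: O‑sulfonylation (triflation) of the remaining phenol gives an aryl triflate that the ortho carbonyl activates for oxidative addition.

**Step 3 (key step)**
Reactants: 5 7‑(benzyloxy)‑2,2‑dimethyl‑4‑oxo‑4H‑benzo[d][1,3]dioxin‑5‑yl trifluoromethanesulfonate; 6 propanal; 7 hydrazine monohydrate
Product: 9 7‑(benzyloxy)‑2,2‑dimethyl‑5‑propyl‑4H‑benzo[d][1,3]dioxin‑4‑one, via propanal hydrazone 8 (not isolated)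
Conditions: EtCHO (1.6 eq), N2H4·H2O (1.5 eq), THF, rt, then 4 Å MS; add to 5, Ni(cod)2 (10 mol%), PMe3 (20 mol%), DBU (2 eq), THF, 60 °C
Reagents that add atoms: propanal CCC=O
Why: Ni‑catalysed denitrogenative cross‑coupling of an N–H hydrazone with an aryl triflate (Wolff–Kishner‑type carbonyl umpolung): Ni(0) inserts into Ar–OTf, the hydrazone binds through nitrogen and is deprotonated by DBU, loss of N2 turns C1 of propanal into a Ni‑bound propyl carbanion, and reductive elimination forms the aryl–CH2 bond between two natively electrophilic carbons; no stereocentre is formed.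

**Step 4**
Reactants: 9 7‑(benzyloxy)‑2,2‑dimethyl‑5‑propyl‑4H‑benzo[d][1,3]dioxin‑4‑one; 10 iodomethane
Product: 13 4‑(benzyloxy)‑2‑methoxy‑6‑propylbenzoic acid, via dipotassium 4‑(benzyloxy)‑2‑oxido‑6‑propylbenzoate 11 (not isolated), via methyl 4‑(benzyloxy)‑2‑methoxy‑6‑propylbenzoate 12 (not isolated)
Conditions: KOH, DMSO–H2O, 60 °C; MeI (3 eq), rt; then 6 M KOH, 100 °C; cold HCl
Reagents that add atoms: iodomethane CI; potassium hydroxide [K+].[OH-]
Why: one‑pot acyl substitution by hydroxide (dioxinone opening with loss of acetone), Williamson O‑methylation of phenoxide and carboxylate, then BAc2 saponification of the hindered methyl ester in hot KOH/DMSO; the benzyl ether is inert throughout.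

**Step 5**
Reactants: 9 7‑(benzyloxy)‑2,2‑dimethyl‑5‑propyl‑4H‑benzo[d][1,3]dioxin‑4‑one
Product: 14 7‑hydroxy‑2,2‑dimethyl‑5‑propyl‑4H‑benzo[d][1,3]dioxin‑4‑one
Conditions: H2 (1 atm), 10% Pd/C, EtOAc, rt
Reagents that add atoms: none
Why: catalytic hydrogenolysis of the aryl benzyl ether; the dioxinone and the arene are untouched.

**Step 6**
Reactants: 14 7‑hydroxy‑2,2‑dimethyl‑5‑propyl‑4H‑benzo[d][1,3]dioxin‑4‑one; 15 benzyl alcohol
Product: 16 benzyl 2,4‑dihydroxy‑6‑propylbenzoate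
Conditions: BnOH (5 eq), NaH (2.5 eq), THF, 0 → 60 °C; 1 M HCl
Reagents that add atoms: benzyl alcohol OCc1ccccc1
Why: alkoxide ring‑opening of the dioxinone (addition–elimination transesterification) is made irreversible by loss of acetone and gives the benzyl ester with both phenols free.

**Step 7**
Reactants: 13 4‑(benzyloxy)‑2‑methoxy‑6‑propylbenzoic acid; 16 benzyl 2,4‑dihydroxy‑6‑propylbenzoate
Product: 18 benzyl 4‑{[4‑(benzyloxy)‑2‑methoxy‑6‑propylbenzoyl]oxy}‑2‑hydroxy‑6‑propylbenzoate, via 4‑(benzyloxy)‑2‑methoxy‑6‑propylbenzoic trifluoroacetic anhydride 17 (not isolated)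
Conditions: TFAA (5 eq), toluene, rt
Reagents that add atoms: none
Why: mixed‑anhydride (TFAA) esterification, the classical depside coupling; the hindered electron‑rich acid reacts through an acylium‑like mixed anhydride at the free 4‑OH, while the 2‑OH is hydrogen‑bonded to the ester carbonyl and stays free.

**Step 8**
Reactants: 18 benzyl 4‑{[4‑(benzyloxy)‑2‑methoxy‑6‑propylbenzoyl]oxy}‑2‑hydroxy‑6‑propylbenzoate
Product: 19 2‑hydroxy‑4‑[(4‑hydroxy‑2‑methoxy‑6‑propylbenzoyl)oxy]‑6‑propylbenzoic acid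
Conditions: H2 (1 atm), 10% Pd/C, EtOAc, rt
Reagents that add atoms: none
Why: hydrogenolysis removes the benzyl ester and the benzyl ether together; the aryl ester and the methyl ether are stable.

**Compound list**
1 | 5,7‑dihydroxy‑2,2‑dimethyl‑4H‑benzo[d][1,3]dioxin‑4‑one | CC1(C)Oc2cc(O)cc(O)c2C(=O)O1 | starting material
2 | benzyl bromide | BrCc1ccccc1 | starting material
3 | 7‑(benzyloxy)‑5‑hydroxy‑2,2‑dimethyl‑4H‑benzo[d][1,3]dioxin‑4‑one | CC1(C)Oc2cc(OCc3ccccc3)cc(O)c2C(=O)O1 | intermediate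
4 | trifluoromethanesulfonic anhydride | O=S(=O)(OS(=O)(=O)C(F)(F)F)C(F)(F)F | starting material
5 | 7‑(benzyloxy)‑2,2‑dimethyl‑4‑oxo‑4H‑benzo[d][1,3]dioxin‑5‑yl trifluoromethanesulfonate | CC1(C)Oc2cc(OCc3ccccc3)cc(OS(=O)(=O)C(F)(F)F)c2C(=O)O1 | intermediate
6 | propanal | CCC=O | starting material
7 | hydrazine monohydrate | NN.O | starting material
8 | propanal hydrazone (not isolated) | CC/C=N/N | intermediate
9 | 7‑(benzyloxy)‑2,2‑dimethyl‑5‑propyl‑4H‑benzo[d][1,3]dioxin‑4‑one | CCCc1cc(OCc2ccccc2)cc2OC(C)(C)OC(=O)c12 | intermediate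
10 | iodomethane | CI | starting material
11 | dipotassium 4‑(benzyloxy)‑2‑oxido‑6‑propylbenzoate (not isolated) | CCCc1cc(OCc2ccccc2)cc([O-])c1C(=O)[O-].[K+].[K+] | intermediate
12 | methyl 4‑(benzyloxy)‑2‑methoxy‑6‑propylbenzoate (not isolated) | CCCc1cc(OCc2ccccc2)cc(OC)c1C(=O)OC | intermediate
13 | 4‑(benzyloxy)‑2‑methoxy‑6‑propylbenzoic acid | CCCc1cc(OCc2ccccc2)cc(OC)c1C(=O)O | intermediate
14 | 7‑hydroxy‑2,2‑dimethyl‑5‑propyl‑4H‑benzo[d][1,3]dioxin‑4‑one | CCCc1cc(O)cc2OC(C)(C)OC(=O)c12 | intermediate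
15 | benzyl alcohol | OCc1ccccc1 | starting material
16 | benzyl 2,4‑dihydroxy‑6‑propylbenzoate | CCCc1cc(O)cc(O)c1C(=O)OCc1ccccc1 | intermediate
17 | 4‑(benzyloxy)‑2‑methoxy‑6‑propylbenzoic trifluoroacetic anhydride (not isolated) | CCCc1cc(OCc2ccccc2)cc(OC)c1C(=O)OC(=O)C(F)(F)F | intermediate
18 | benzyl 4‑{[4‑(benzyloxy)‑2‑methoxy‑6‑propylbenzoyl]oxy}‑2‑hydroxy‑6‑propylbenzoate | CCCc1cc(OC(=O)c2c(CCC)cc(OCc3ccccc3)cc2OC)cc(O)c1C(=O)OCc1ccccc1 | intermediate
19 | 2‑hydroxy‑4‑[(4‑hydroxy‑2‑methoxy‑6‑propylbenzoyl)oxy]‑6‑propylbenzoic acid | CCCc1cc(OC(=O)c2c(CCC)cc(O)cc2OC)cc(O)c1C(=O)O | target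

**Totals**
Total step count: 8.
Longest linear sequence: 7 steps (1 → 2 → 3 → 5 → 6 → 7 → 8); the acid branch (1 → 2 → 3 → 4 → 7 → 8) is 6.

**Three steps most likely to fail**

Step 3. The coupling uses an enolisable aliphatic hydrazone on a base‑sensitive dioxinone triflate. Likely failure modes are reduction of the triflate to Ar–H, N‑arylation, or opening of the dioxinone by traces of hydrazine. Fallback: set out from 5 and deliver the same carbon as a diazo nucleophile. Propanal N‑tosylhydrazone F1 (from 6 and tosylhydrazide, MeOH, rt) is coupled with 5 under Barluenga conditions (Pd2(dba)3, XPhos, LiOtBu, dioxane, 90 °C; Pd‑carbene migratory insertion, then β‑hydride elimination). This gives 7‑(benzyloxy)‑2,2‑dimethyl‑5‑[(E)‑prop‑1‑en‑1‑yl]‑4H‑benzo[d][1,3]dioxin‑4‑one F2. Diimide (2‑nitrobenzenesulfonohydrazide, Et3N, CH2Cl2, rt) then saturates the alkene without touching the benzyl ether, and the route is rejoined at 9.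

Step 6. The 7‑phenoxide formed under the basic conditions deactivates the dioxinone carbonyl, so benzyl‑oxide opening may be sluggish. Fallback: set out from 14 and hydrolyse it with KOH in aqueous DMSO (60 °C, cold acidification) to 2,4‑dihydroxy‑6‑propylbenzoic acid F3. Selective alkylation of its carboxylate with 2 (KHCO3, DMF, rt) rejoins the route at 16.

Step 7. The 2,6‑disubstituted acid is hindered, and Friedel–Crafts C‑acylation or acylation at the 2‑OH could compete. Fallback: set out from 13 and 14, so that the nucleophile has only one hydroxyl. Acid 13 is converted with oxalyl chloride (cat. DMF, CH2Cl2) into 4‑(benzyloxy)‑2‑methoxy‑6‑propylbenzoyl chloride F4. This acylates 14 (Et3N, DMAP, CH2Cl2) to give 2,2‑dimethyl‑4‑oxo‑5‑propyl‑4H‑benzo[d][1,3]dioxin‑7‑yl 4‑(benzyloxy)‑2‑methoxy‑6‑propylbenzoate F5. Hydrogenolysis (H2, Pd/C, EtOAc) gives 2,2‑dimethyl‑4‑oxo‑5‑propyl‑4H‑benzo[d][1,3]dioxin‑7‑yl 4‑hydroxy‑2‑methoxy‑6‑propylbenzoate F6. LiOH in THF–H2O at 0 °C then opens the planar dioxinone, which should react faster than the shielded, phenoxide‑deactivated depside ester, and the route is rejoined at 19.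

**Further compounds**
F1 | step 3 | propanal N‑tosylhydrazone | CC/C=N/NS(=O)(=O)c1ccc(C)cc1
F2 | step 3 | 7‑(benzyloxy)‑2,2‑dimethyl‑5‑[(E)‑prop‑1‑en‑1‑yl]‑4H‑benzo[d][1,3]dioxin‑4‑one | C/C=C/c1cc(OCc2ccccc2)cc2OC(C)(C)OC(=O)c12
F3 | step 6 | 2,4‑dihydroxy‑6‑propylbenzoic acid | CCCc1cc(O)cc(O)c1C(=O)O
F4 | step 7 | 4‑(benzyloxy)‑2‑methoxy‑6‑propylbenzoyl chloride | CCCc1cc(OCc2ccccc2)cc(OC)c1C(=O)Cl
F5 | step 7 | 2,2‑dimethyl‑4‑oxo‑5‑propyl‑4H‑benzo[d][1,3]dioxin‑7‑yl 4‑(benzyloxy)‑2‑methoxy‑6‑propylbenzoate | CCCc1cc(OC(=O)c3c(CCC)cc(OCc4ccccc4)cc3OC)cc2OC(C)(C)OC(=O)c12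
F6 | step 7 | 2,2‑dimethyl‑4‑oxo‑5‑propyl‑4H‑benzo[d][1,3]dioxin‑7‑yl 4‑hydroxy‑2‑methoxy‑6‑propylbenzoate | CCCc1cc(OC(=O)c3c(CCC)cc(O)cc3OC)cc2OC(C)(C)OC(=O)c12
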